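The route rests on cutting the C4–C5 bond of ring A (cheilanthane numbering). The C6 carbinol is read as a ketone. This turns the ring-fusion carbon C5 into the nucleophilic end of a C5=C6 silyl enol ether. The gem-dimethyl carbon C4 is read as a tertiary radical or cation made by hydrogen-atom transfer to an isopropenyl group. In one operation the key step creates the last methyl group and the C4 quaternary centre, closes ring A onto the complete B/C/D tricycle, and releases the C6 ketone. This is the first C–C bond of the presumed biosynthesis, made last. The precursor is enol ether 18, an oxocene-fused octalin bearing a 4-methylpent-4-enyl chain on C10.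

Key step: step 13

Remark on numbering: ring A = C1–C5 and C10; ring B = C5–C10; ring C = C8, C9, C11–C14; ring D (oxocene) = O, C13–C19, with the chain C14–C15–C16–C17(Me)=C18–C19–O–C13. β is the face of the methyl groups on C8 and C10; α is the face of H-5, H-9 and H-14.
Assumption: isomerically pure (E)-geranylacetone, tributyl(prop-1-yn-1-yl)stannane, allyl bromide and 5-bromo-2-methylpent-1-ene are taken as purchasable.

Step 1
Reactants: 1 (E)-geranylacetone
Product: 2 (5E,9E)-11-hydroxy-6,10-dimethylundeca-5,9-dien-2-one
Conditions: SeO2 (cat.), t-BuOOH, salicylic acid (cat.), CH2Cl2, 0 °C to rt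
Reagents that add atoms: tert-butyl hydroperoxide, CC(C)(C)OO
Why: Selenium dioxide allylic oxidation (ene reaction, then [2,3]-shift) should hydroxylate the (E)-methyl group of the terminal, most accessible trisubstituted alkene, which makes this carbon C7 and fixes the E geometry of the future C8=C9 bond.

Step 2
Reactants: 2 (5E,9E)-11-hydroxy-6,10-dimethylundeca-5,9-dien-2-one
Product: 3 (5E,9E)-11-bromo-6,10-dimethylundeca-5,9-dien-2-one
Conditions: CBr4, PPh3, CH2Cl2, 0 °C
Reagents that add atoms: carbon tetrabromide, BrC(Br)(Br)Br
Why: The Appel reaction converts the primary allylic alcohol into the bromide under neutral conditions, without allylic transposition and without touching the methyl ketone.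

Step 3
Reactants: 3 (5E,9E)-11-bromo-6,10-dimethylundeca-5,9-dien-2-one; 4 tributyl(prop-1-yn-1-yl)stannane
Product: 5 (5E,9E)-6,10-dimethylpentadeca-5,9-dien-13-yne-2,12-dione
Conditions: Pd2(dba)3 (cat.), AsPh3, CO (3 atm), THF, 45 °C
Reagents that add atoms: carbon monoxide, [C-]#[O+]
Why: In this carbonylative Stille coupling, zerovalent palladium ionises the allylic bromide, CO inserts at the unhindered primary terminus (C7) of the syn π-allyl complex with the E alkene retained, and the fast-transferring alkynyl group gives the ynone that carries C6, C5, C10 and the C10 methyl.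

Step 4
Reactants: 5 (5E,9E)-6,10-dimethylpentadeca-5,9-dien-13-yne-2,12-dione
Product: 6 (5E,9E,12S)-12-hydroxy-6,10-dimethylpentadeca-5,9-dien-13-yn-2-one
Conditions: Ru[(S,S)-TsNCH(Ph)CH(Ph)NH](p-cymene) (cat.), i-PrOH, rt
Reagents that add atoms: none
Why: Noyori-type asymmetric transfer hydrogenation under base-free conditions reduces alkynyl ketones far faster than dialkyl ketones, and the (S,S) catalyst should set the (S) carbinol (C6), with the alkyne playing the role of the aryl group of aryl ketones.

Step 5
Reactants: 6 (5E,9E,12S)-12-hydroxy-6,10-dimethylpentadeca-5,9-dien-13-yn-2-one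
Product: 7 (5E,9E,12S)-12-(tert-butyldimethylsilyloxy)-6,10-dimethylpentadeca-5,9-dien-13-yn-2-one
Conditions: TBSCl, imidazole, DMF, rt
Reagents that add atoms: tert-butyldimethylsilyl chloride, CC(C)(C)[Si](C)(C)Cl
Why: Standard silylation gives a bulky, non-migrating propargylic ether that will serve as the stereocontrol element of the cyclisation.

Step 6
Reactants: 7 (5E,9E,12S)-12-(tert-butyldimethylsilyloxy)-6,10-dimethylpentadeca-5,9-dien-13-yn-2-one
Product: 9 bicyclic hydroxy ketone (rings B/C trans-fused; 5(10)-ene; 6α-OTBS; 8β-Me; 9α-H; 13α-OH; 13β-Me; 14α-H; 14β-3-oxobutyl), via tricyclic enol ether 8 (not isolated)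
Conditions: [(2-biphenylyl)(t-Bu)2PAu(NCMe)]SbF6 (5 mol%), CH2Cl2, -20 °C to rt; then 0.5 M aq. oxalic acid, THF, 0 °C
Reagents that add atoms: water, O
Why: In this enyne-initiated polyene cyclisation by cationic monovalent gold (6-endo-dig), C9 attacks the activated alkyne at C10 (distal to the silyloxy group), the C8 and C13 cations are relayed through chair-like folds of the two E alkenes (8β-Me, 9α-H, 14α-H), the ketone oxygen caps C13 anti, from the α face, the pseudo-equatorial 6-OTBS (an axial one would clash with the 8-methyl) selects the fold and thus the absolute configuration, and mild acid hydrolyses enol ether 8.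

Step 7
Reactants: 9 bicyclic hydroxy ketone
Product: 10 bicyclic hydroxy diene (as 9 but 14β-CH2CH2C(CH3)=CH2)
Conditions: Ph3PCH3Br, KOt-Bu (3 equiv. each), THF, 0 °C to rt
Reagents that add atoms: methyltriphenylphosphonium bromide, C[P+](c1ccccc1)(c1ccccc1)c1ccccc1.[Br-]
Why: Wittig methylenation of the unhindered methyl ketone proceeds with excess ylide, which merely deprotonates the tertiary alcohol.

Step 8
Reactants: 10 bicyclic hydroxy diene; 11 allyl bromide
Product: 12 13α-O-allyl ether of 10
Conditions: KH, 18-crown-6 (cat.), THF, 0 to 40 °C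
Reagents that add atoms: none
Why: This is a Williamson etherification, in which the naked potassium alkoxide of the equatorial tertiary alcohol is alkylated by the very reactive, unhindered allylic halide with no change at C13.

Step 9
Reactants: 12 13α-O-allyl ether
Product: 13 B/C/D tricycle (ring D oxocene closed; 17Z; 6α-OTBS; 5(10)-ene)
Conditions: second-generation Grubbs catalyst (5 mol%), CH2Cl2 (2 mM), reflux
Reagents that add atoms: none
Why: In this ring-closing metathesis, the trans-diequatorial C13–O and C14–C15 bonds and the fully substituted C13 pre-organise the two chains, the eight-membered ring allows only the Z alkene, and the hindered trisubstituted C5=C10 alkene stays inert.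

Step 10
Reactants: 13 B/C/D tricycle silyl ether
Product: 14 tricyclic allylic alcohol (6α-OH; 5(10)-ene)
Conditions: TBAF, THF, rt
Reagents that add atoms: none
Why: Fluoride-induced desilylation is neutral to slightly basic and leaves the acid-sensitive tertiary allylic ether of ring D untouched.

Step 11
Reactants: 14 tricyclic allylic alcohol
Product: 15 tricyclic enone (C6 ketone; C5=C10; 10-Me)
Conditions: MnO2, CH2Cl2, rt
Reagents that add atoms: none
Why: Manganese dioxide oxidises only the allylic alcohol, so the stereocentre that steered the cyclisation is converted into the carbonyl that activates C10 and C5.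

Step 12
Reactants: 15 tricyclic enone; 16 5-bromo-2-methylpent-1-ene
Product: 18 triethylsilyl enol ether (C5=C6-OSiEt3; 10β-Me; 10α-4-methylpent-4-enyl), via Grignard reagent 17 (not isolated)
Conditions: 16, Mg, THF; then CuBr·SMe2 (20 mol%), HMPA, Et3SiCl, 15, THF, -78 to -40 °C; Et3N, pentane work-up
Reagents that add atoms: chlorotriethylsilane, CC[Si](Cl)(CC)CC
Why: In this chlorosilane-accelerated conjugate addition of a Grignard reagent under monovalent copper catalysis, the organocopper should reach C10 from the α face, anti to the axial 8β-methyl that sits 1,3 to C10 (the bias that also sends alkylation of related decalone enolates to the equatorial side), so the chain becomes α and the resident methyl β, and silylation locks the enolate regiospecifically as the C5=C6 enol ether.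

Step 13
Reactants: 18 triethylsilyl enol ether
Product: 20 tetracyclic trans-fused 6-ketone (5α-H), via cis-fused 5β-H ketone 19 (not isolated)
Conditions: [N,N'-bis(3,5-di-tert-butylsalicylidene)-1,2-cyclohexanediaminato]cobalt (10 mol%), 1-fluoro-2,4,6-trimethylpyridinium triflate, PhSiH3, 2,4,6-collidine, PhCF3, 0 °C to rt; then DBU, toluene, rt
Reagents that add atoms: none
Why: Proposed new method: a cobalt hydride generated from the divalent cobalt salen complex, the N-fluoropyridinium oxidant and PhSiH3 should transfer a hydrogen atom to the CH2 terminus of the isopropenyl group, creating the second C4 methyl and a tertiary C4 radical that either adds directly to C5 of the enol ether or is first oxidised through an alkylcobalt species to the C4 cation, both paths ending in the C6 silyloxycarbenium ion, which loses the silyl group to give the ketone. The closest known reaction types are cobalt-catalysed hydrogen-atom-transfer radical-polar crossover cyclisations of 1,1-disubstituted alkenes onto arene, alkene and heteroatom nucleophiles, and cation-olefin cyclisations terminated by silyl enol ethers, whose union on a silyl enol ether has not been shown. Ring A (C4, C3, C2, C1, C10, C5) closes in the 6-exo-trig mode on the C5=C6 bond by formation of the C4–C5 bond. C4 is not stereogenic and the only new stereocentre, C5, is put under thermodynamic control, because DBU equilibrates any cis-fused ketone 19 through the C6 enolate to the trans-fused 5α-H ketone 20, in which C4 is equatorial on ring B. The step needs hydrogen-atom transfer to the chain alkene only, which the bulky salen ligand should secure because the ring D alkene and the enol ether are trisubstituted and flanked by fully substituted carbons, while attack at C5 rather than C7 is fixed by the enol ether made in step 12. Added collidine ties up the Et3SiOTf released, so that the tertiary allylic ether of ring D is not ionised.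

Step 14
Reactants: 20 tetracyclic trans-fused 6-ketone
Product: 21 target CNP0179324.1 (13α,19-epoxycheilanth-17Z-en-6α-ol)
Conditions: SmI2, H2O, Et3N, THF, rt
Reagents that add atoms: none
Why: In this single-electron (dissolving-metal type) ketone reduction by divalent samarium, the C6 ketyl/carbanion is protonated so that oxygen takes the uncrowded equatorial 6α position, away from the three axial β methyls on C4, C8 and C10 (hydride reagents would attack from the α face and give the 6β alcohol), and the trisubstituted alkene and the γ,γ-disubstituted allylic ether are not reduced.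

Compound list
1 | (E)-geranylacetone, (5E)-6,10-dimethylundeca-5,9-dien-2-one | CC(C)=CCC/C(C)=C/CCC(C)=O | starting material
2 | (5E,9E)-11-hydroxy-6,10-dimethylundeca-5,9-dien-2-one | OC/C(C)=C/CC/C(C)=C/CCC(C)=O | intermediate
3 | (5E,9E)-11-bromo-6,10-dimethylundeca-5,9-dien-2-one | BrC/C(C)=C/CC/C(C)=C/CCC(C)=O | intermediate
4 | tributyl(prop-1-yn-1-yl)stannane | CC#C[Sn](CCCC)(CCCC)CCCC | starting material
5 | (5E,9E)-6,10-dimethylpentadeca-5,9-dien-13-yne-2,12-dione | CC#CC(=O)C/C(C)=C/CC/C(C)=C/CCC(C)=O | intermediate
6 | (5E,9E,12S)-12-hydroxy-6,10-dimethylpentadeca-5,9-dien-13-yn-2-one | CC#C[C@@H](O)C/C(C)=C/CC/C(C)=C/CCC(C)=O | intermediate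
7 | (5E,9E,12S)-12-(tert-butyldimethylsilyloxy)-6,10-dimethylpentadeca-5,9-dien-13-yn-2-one | CC#C[C@@H](O[Si](C)(C)C(C)(C)C)C/C(C)=C/CC/C(C)=C/CCC(C)=O | intermediate
8 | tricyclic enol ether: rings B/C plus a dihydropyran (O joins C13α and C17, C16=C17, 17-Me), 5(10)-ene, 6α-OTBS, 8β-Me, 9α-H, 13β-Me, 14α-H | O1[C@@]2(C)CC[C@@H]3C(C)=C[C@@H](O[Si](C)(C)C(C)(C)C)C[C@@]3(C)[C@@H]2CC=C1C | intermediate
9 | bicyclic hydroxy ketone: trans-fused rings B/C, 5(10)-ene with 10-Me, 6α-OTBS, 8β-Me, 9α-H, 13α-OH, 13β-Me, 14α-H, 14β-(3-oxobutyl) | O[C@@]1(C)CC[C@@H]2C(C)=C[C@@H](O[Si](C)(C)C(C)(C)C)C[C@@]2(C)[C@@H]1CCC(C)=O | intermediate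
10 | bicyclic hydroxy diene: as 9 with 14β-(3-methylbut-3-enyl) | O[C@@]1(C)CC[C@@H]2C(C)=C[C@@H](O[Si](C)(C)C(C)(C)C)C[C@@]2(C)[C@@H]1CCC(C)=C | intermediate
11 | allyl bromide | C=CCBr | starting material
12 | 13α-O-allyl ether of 10 | C=CCO[C@@]1(C)CC[C@@H]2C(C)=C[C@@H](O[Si](C)(C)C(C)(C)C)C[C@@]2(C)[C@@H]1CCC(C)=C | intermediate
13 | B/C/D tricycle: oxocene ring D (17Z, 17-Me) trans-fused at C13/C14, 5(10)-ene, 6α-OTBS | C/C1=C/CO[C@@]2(C)CC[C@@H]3C(C)=C[C@@H](O[Si](C)(C)C(C)(C)C)C[C@@]3(C)[C@@H]2CC1 | intermediate
14 | tricyclic allylic alcohol: as 13 with 6α-OH | C/C1=C/CO[C@@]2(C)CC[C@@H]3C(C)=C[C@@H](O)C[C@@]3(C)[C@@H]2CC1 | intermediate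
15 | tricyclic enone: C6 ketone conjugated with C5=C10, 10-Me | C/C1=C/CO[C@@]2(C)CC[C@@H]3C(C)=CC(=O)C[C@@]3(C)[C@@H]2CC1 | intermediate
16 | 5-bromo-2-methylpent-1-ene | C=C(C)CCCBr | starting material
17 | (4-methylpent-4-en-1-yl)magnesium bromide | C=C(C)CCC[Mg]Br | intermediate
18 | triethylsilyl enol ether: C5=C6-OSiEt3, 10β-Me, 10α-(4-methylpent-4-enyl), rings B/C/D as in 15 | C/C1=C/CO[C@@]2(C)CC[C@@H]3[C@@](C)(CCCC(C)=C)C=C(O[Si](CC)(CC)CC)C[C@@]3(C)[C@@H]2CC1 | intermediate
19 | cis-fused tetracyclic 6-ketone (5β-H) | C/C1=C/CO[C@@]2(C)CC[C@@H]3[C@@]4(C)CCCC(C)(C)[C@H]4C(=O)C[C@@]3(C)[C@@H]2CC1 | intermediate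
20 | trans-fused tetracyclic 6-ketone (5α-H) | C/C1=C/CO[C@@]2(C)CC[C@@H]3[C@@]4(C)CCCC(C)(C)[C@@H]4C(=O)C[C@@]3(C)[C@@H]2CC1 | intermediate
21 | CNP0179324.1, 13α,19-epoxycheilanth-17Z-en-6α-ol | C/C1=C/CO[C@@]2(C)CC[C@@H]3[C@@]4(C)CCCC(C)(C)[C@@H]4[C@@H](O)C[C@@]3(C)[C@@H]2CC1 | target

Total step count: 14. Longest linear sequence: 14 steps (from 1).

Steps most likely to fail

Step 13. The enol ether may be fluorinated or desilylated before the C–C bond forms. Reversible hydrogen-atom transfer may only isomerise the chain alkene. Closure at the very crowded C5 may be too slow.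
The fallback uses known chemistry, sets out from enone 15 and returns at ketone 20.
- Copper-catalysed conjugate addition of the Grignard reagent of 2-(3-bromopropyl)-2-methyl-1,3-dioxolane to 15, with the same α-face bias and an aqueous work-up, would give the keto ketal F1.
- PPTS in wet acetone would free the diketone F2.
- KOt-Bu in t-BuOH would close ring A by intramolecular aldol condensation of C5 onto the C4 ketone, giving the tetracyclic enone F3. Only the C5 enolate can form a six-membered ring that can dehydrate.
- Conjugate addition of Me2CuLi to C4, followed by protonation and base equilibration at C5, would give 20.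

Step 6. The cascade may be interrupted by early proton loss after ring B. A 5-exo closure may compete. The ketone may bind the gold cation.
The fallback changes the way the cascade is terminated, sets out from 7 and returns at 9.
- Ethylene glycol and PPTS in benzene would mask the ketone as the dioxolane F4.
- Gold-catalysed hydroxycyclisation in wet dioxane would let external water capture the C13 cation from the α face, giving the tertiary alcohol F5.
- PPTS in wet acetone would then release 9.

Step 12. Addition at the hindered β-carbon may not take place, or facial selectivity at C10 may be poor.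
The fallback replaces steric approach control by a directed reaction, sets out from allylic alcohol 14 and returns at 18.
- Hydroxyl-directed Simmons–Smith cyclopropanation (Et2Zn, CH2I2) would deliver CH2 to the α face of C5=C10, syn to the 6α-OH, giving the cyclopropyl carbinol F6.
- Dess–Martin oxidation would give the cyclopropyl ketone F7.
- Homoconjugate opening at the cyclopropane CH2 (the future C1) would follow, using the cuprate made from 4-bromo-2-methylbut-1-ene. The C5–CH2 bond, which is aligned with the carbonyl, cleaves, and trapping with Et3SiCl would give 18.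

Further compounds
F1 | step 13 | keto ketal: C6 ketone, 10β-Me, 10α-[3-(2-methyl-1,3-dioxolan-2-yl)propyl] | C/C1=C/CO[C@@]2(C)CC[C@@H]3[C@@](C)(CCCC4(C)OCCO4)CC(=O)C[C@@]3(C)[C@@H]2CC1
F2 | step 13 | diketone: C6 ketone, 10β-Me, 10α-(4-oxopentyl) | C/C1=C/CO[C@@]2(C)CC[C@@H]3[C@@](C)(CCCC(C)=O)CC(=O)C[C@@]3(C)[C@@H]2CC1
F3 | step 13 | tetracyclic enone: C6 ketone conjugated with C4=C5, 4-Me | C/C1=C/CO[C@@]2(C)CC[C@@H]3[C@@]4(C)CCCC(C)=C4C(=O)C[C@@]3(C)[C@@H]2CC1
F4 | step 6 | ethylene ketal of 7 | CC#C[C@@H](O[Si](C)(C)C(C)(C)C)C/C(C)=C/CC/C(C)=C/CCC1(C)OCCO1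
F5 | step 6 | ethylene ketal of 9 (13α-OH free) | O[C@@]1(C)CC[C@@H]2C(C)=C[C@@H](O[Si](C)(C)C(C)(C)C)C[C@@]2(C)[C@@H]1CCC3(C)OCCO3
F6 | step 12 | cyclopropyl carbinol: 5α,10α-methylene bridge, 6α-OH | C/C1=C/CO[C@@]2(C)CC[C@@H]3[C@@]4(C)C[C@H]4[C@@H](O)C[C@@]3(C)[C@@H]2CC1
F7 | step 12 | cyclopropyl ketone: 5α,10α-methylene bridge, C6 ketone | C/C1=C/CO[C@@]2(C)CC[C@@H]3[C@@]4(C)C[C@H]4C(=O)C[C@@]3(C)[C@@H]2CC1
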